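**Retrosynthetic overview**

1. The target is traced back (benzyl ether hydrogenolysis, 3-O-methylation, C3 hydroxylation) to a 3-unsubstituted flavone, and ring C is opened at O1–C2 to an ortho-hydroxyaryl ynone.
2. The strategy rests on ring A: oxygen sits on three contiguous carbons (C8a, C8, C7), C6 and C5 are unsubstituted, and C4a carries the acyl carbon C4. This is the pattern of a 1,1,2,3-tetraoxygenated butadiene (C8a, C8, C7, C6) added across a terminal acetylenic ketone (C5, C4a).
3. Ring A is therefore built by Diels–Alder reaction and aromatisation of 1,2,3-trimethoxy-1-(trimethylsilyloxy)buta-1,3-diene with the terminal alkyne of a ring B diynone, forming C5–C6 and C4a–C8a and freeing the C8a hydroxyl.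
4. The diene comes from methyl acetoacetate (diazo transfer, O–H insertion, enol ether, silyl ketene acetal). The diynone comes from 2-hydroxy-4,5-dimethoxybenzaldehyde (benzylation, alkyne homologation, acetylide addition to 3-(trimethylsilyl)propynal with desilylation, oxidation).
5. Ring order: ring B is bought, ring A is formed by the cycloaddition, ring C by 6-endo-dig oxa-Michael closure.

Key step: step 9

Assumption: the alkene geometries drawn for 5, 6 and 7 are the expected major isomers and are without consequence, because these carbons all end up in aromatic ring A. Compounds 3, 4, 13, 14 and 16 are racemic and their stereocentres are destroyed later, so the achiral target needs no stereocontrol.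

**Route**

Step 1
Reactants: 1 methyl acetoacetate
Product: 2 methyl 2-diazo-3-oxobutanoate
Conditions: 4-acetamidobenzenesulfonyl azide, Et3N, MeCN, 0 °C → rt
Reagents that add atoms: 4-acetamidobenzenesulfonyl azide, CC(=O)Nc1ccc(cc1)S(=O)(=O)N=[N+]=[N-]
Why: Regitz diazo transfer, in which the doubly activated methylene of the β-keto ester is deprotonated by the amine and takes the diazo group from the sulfonyl azide.

Step 2
Reactants: 2 methyl 2-diazo-3-oxobutanoate
Product: 3 methyl 2-methoxy-3-oxobutanoate
Conditions: Rh2(OAc)4 (1 mol %), MeOH (5 equiv), CH2Cl2, reflux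
Reagents that add atoms: methanol, CO
Why: Rhodium carbenoid O–H insertion, a reliable way to α-alkoxy β-keto esters from acceptor/acceptor diazo compounds; the new stereocentre is racemic and is erased in step 3.

Step 3
Reactants: 3 methyl 2-methoxy-3-oxobutanoate
Product: 5 methyl (2Z)-2,3-dimethoxybut-2-enoate, via dimethyl ketal 4 (not isolated)
Conditions: HC(OMe)3, H2SO4 (cat.), MeOH, rt; then distillation from the acid
Reagents that add atoms: trimethyl orthoformate, COC(OC)OC
Why: Acid-catalysed ketalisation with the orthoformate as water scavenger and elimination of methanol toward the ester (enol ether formation, as used for 3-alkoxycrotonates); either alkene isomer, or the non-conjugated enol ether, should converge on the same dienolate in step 4.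

Step 4
Reactants: 5 methyl (2Z)-2,3-dimethoxybut-2-enoate
Product: 7 (1Z)-1,2,3-trimethoxy-1-(trimethylsilyloxy)buta-1,3-diene, via lithium dienolate 6 (not isolated)
Conditions: LiN(i-Pr)2 (LDA), THF, −78 °C; Me3SiCl, −78 °C → rt; pentane, filtration, distillation; used at once
Reagents that add atoms: chlorotrimethylsilane, C[Si](C)(C)Cl
Why: Vinylogous (γ) deprotonation of the β-alkoxy enoate and O-silylation of the extended enolate, the standard preparation of 1-alkoxy-1-silyloxy vinylketene acetal dienes.

Step 5
Reactants: 8 2-hydroxy-4,5-dimethoxybenzaldehyde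
Product: 9 2-(benzyloxy)-4,5-dimethoxybenzaldehyde
Conditions: BnBr, K2CO3, DMF, 60 °C
Reagents that add atoms: benzyl bromide, BrCc1ccccc1
Why: Williamson ether synthesis on the phenoxide, to which the aldehyde and the methyl ethers are inert.

Step 6
Reactants: 9 2-(benzyloxy)-4,5-dimethoxybenzaldehyde
Product: 10 1-(benzyloxy)-2-ethynyl-4,5-dimethoxybenzene
Conditions: dimethyl (1-diazo-2-oxopropyl)phosphonate, K2CO3, MeOH, rt
Reagents that add atoms: dimethyl (1-diazo-2-oxopropyl)phosphonate, COP(=O)(OC)C(=[N+]=[N-])C(C)=O
Why: Ohira–Bestmann (Seyferth–Gilbert) homologation, in which methanolysis frees dimethyl (diazomethyl)phosphonate, and Horner–Wadsworth–Emmons-type olefination followed by loss of N2 and a 1,2-shift gives the terminal alkyne under conditions that leave the benzyl ether alone.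

Step 7
Reactants: 10 1-(benzyloxy)-2-ethynyl-4,5-dimethoxybenzene; 11 3-(trimethylsilyl)propynal
Product: 14 1-[2-(benzyloxy)-4,5-dimethoxyphenyl]penta-1,4-diyn-3-ol, via lithium acetylide 12 (not isolated), via silylated diynol 13 (not isolated)
Conditions: n-BuLi (1.0 equiv), THF, −78 °C; 11, −78 → 0 °C; then MeOH, K2CO3 (cat.), rt; H2O work-up
Reagents that add atoms: none
Why: 1,2-Addition of the lithium acetylide to the aldehyde, then methoxide-mediated protodesilylation of the C(sp)–Si bond in the same flask; the carbinol centre is racemic and is oxidised away in step 8.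

Step 8
Reactants: 14 1-[2-(benzyloxy)-4,5-dimethoxyphenyl]penta-1,4-diyn-3-ol
Product: 15 1-[2-(benzyloxy)-4,5-dimethoxyphenyl]penta-1,4-diyn-3-one
Conditions: activated MnO2 (excess), CH2Cl2, 0 °C → rt; filtration through Celite; used at once
Reagents that add atoms: none
Why: MnO2 oxidation of a doubly propargylic alcohol under neutral heterogeneous conditions, which spare the terminal alkyne and let the sensitive diynone be taken on after filtration only.

Step 9
Reactants: 7 (1Z)-1,2,3-trimethoxy-1-(trimethylsilyloxy)buta-1,3-diene; 15 1-[2-(benzyloxy)-4,5-dimethoxyphenyl]penta-1,4-diyn-3-one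
Product: 18 3-[2-(benzyloxy)-4,5-dimethoxyphenyl]-1-(2-hydroxy-3,4-dimethoxyphenyl)prop-2-yn-1-one, via cycloadduct 16 (not isolated), via aryl silyl ether 17 (not isolated)
Conditions: 7 (1.5 equiv), toluene, −20 °C → rt; then 0.5 M HCl, THF, 0 °C
Reagents that add atoms: none
Why: A normal-electron-demand Diels–Alder reaction (concerted but asynchronous, or a Mukaiyama–Michael addition followed by ring closure, with the same outcome) joins the CH2 terminus of diene 7 to the terminal alkyne carbon of 15 (C6–C5) and the ketene acetal carbon to the carbonyl-bearing alkyne carbon (C8a–C4a), giving cyclohexa-1,4-diene 16. Acid then ionises the doubly allylic mixed ketal of 16 with loss of methanol, the silyloxy-stabilised cyclohexadienyl cation loses the C6 proton to give aryl silyl ether 17, and hydrolysis of the O–Si bond frees phenol 18. The closest known reaction type is the benzannulation of 1-alkoxy-1-silyloxy vinylketene acetal dienes with acetylenic carbonyl dienophiles, the diene here carrying one more methoxy group. Ring A is closed by an intermolecular (4+2) cycloaddition that forms both ring bonds in one operation and is then aromatised by 1,4-elimination; no stereocentre survives, since the racemic ketal carbon of 16 becomes C8a. The step needs regioselectivity, secured by the match of the largest HOMO coefficient at the diene CH2 with the largest LUMO coefficient at the β-carbon of the ynone, and chemoselectivity between the two alkynes, secured because the terminal alkyne is unhindered and more electrophilic while the other is shielded and deactivated by the electron-rich aryl group. The phenol, not its methyl ether, should result because methoxide leaves the ketal in preference to the silyloxy group.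

Step 10
Reactants: 18 3-[2-(benzyloxy)-4,5-dimethoxyphenyl]-1-(2-hydroxy-3,4-dimethoxyphenyl)prop-2-yn-1-one
Product: 19 2-[2-(benzyloxy)-4,5-dimethoxyphenyl]-7,8-dimethoxy-4H-chromen-4-one
Conditions: K2CO3, acetone, reflux
Reagents that add atoms: none
Why: Intramolecular oxa-Michael addition (6-endo-dig) of the phenoxide to the β-carbon of the ynone in an aprotic medium, where closure to the chromone is favoured over the 5-exo-dig aurone pathway.

Step 11
Reactants: 19 2-[2-(benzyloxy)-4,5-dimethoxyphenyl]-7,8-dimethoxy-4H-chromen-4-one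
Product: 22 2-[2-(benzyloxy)-4,5-dimethoxyphenyl]-3-hydroxy-7,8-dimethoxy-4H-chromen-4-one, via C3-lithiated flavone 20 (not isolated), via dimethyl boronate 21 (not isolated)
Conditions: LiN(i-Pr)2 (LDA), THF, −78 °C; B(OMe)3, −78 → 0 °C; then AcOH, 30% H2O2, 0 °C → rt
Reagents that add atoms: hydrogen peroxide, OO
Why: C3 lithiation of the flavone (the vinylogous α-position of the pyranone), boration and oxidative C–B to C–O conversion give the flavonol, and the benzyl and methyl ethers should tolerate the amide base at −78 °C and the buffered peroxide.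

Step 12
Reactants: 22 2-[2-(benzyloxy)-4,5-dimethoxyphenyl]-3-hydroxy-7,8-dimethoxy-4H-chromen-4-one
Product: 23 2-[2-(benzyloxy)-4,5-dimethoxyphenyl]-3,7,8-trimethoxy-4H-chromen-4-one
Conditions: MeI, K2CO3, acetone, reflux
Reagents that add atoms: iodomethane, CI
Why: Williamson O-methylation of the acidic 3-hydroxyl, the only free hydroxyl in the molecule.

Step 13
Reactants: 23 2-[2-(benzyloxy)-4,5-dimethoxyphenyl]-3,7,8-trimethoxy-4H-chromen-4-one
Product: 24 2-(2-hydroxy-4,5-dimethoxyphenyl)-3,7,8-trimethoxy-4H-chromen-4-one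
Conditions: H2 (1 atm), Pd/C (10 wt %), EtOAc–MeOH, rt
Reagents that add atoms: none
Why: Catalytic hydrogenolysis of the benzyl aryl ether, under which the tetrasubstituted vinylogous-ester C2=C3 bond of the 3-methoxyflavone and the methyl ethers should not react.

**Compound list**

1 | methyl acetoacetate | COC(=O)CC(C)=O | starting material
2 | methyl 2-diazo-3-oxobutanoate | COC(=O)C(=[N+]=[N-])C(C)=O | intermediate
3 | methyl 2-methoxy-3-oxobutanoate (racemic) | COC(=O)C(OC)C(C)=O | intermediate
4 | methyl 2,3,3-trimethoxybutanoate (racemic dimethyl ketal) | COC(=O)C(OC)C(C)(OC)OC | intermediate (not isolated)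
5 | methyl (2Z)-2,3-dimethoxybut-2-enoate | C/C(OC)=C(/OC)C(=O)OC | intermediate
6 | lithium 1,2,3-trimethoxybuta-1,3-dien-1-olate | C=C(OC)/C(OC)=C(\OC)O[Li] | intermediate (not isolated)
7 | (1Z)-1,2,3-trimethoxy-1-(trimethylsilyloxy)buta-1,3-diene | C=C(OC)/C(OC)=C(\OC)O[Si](C)(C)C | intermediate
8 | 2-hydroxy-4,5-dimethoxybenzaldehyde | COc1cc(O)c(C=O)cc1OC | starting material
9 | 2-(benzyloxy)-4,5-dimethoxybenzaldehyde | COc1cc(OCc2ccccc2)c(C=O)cc1OC | intermediate
10 | 1-(benzyloxy)-2-ethynyl-4,5-dimethoxybenzene | C#Cc1cc(OC)c(OC)cc1OCc1ccccc1 | intermediate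
11 | 3-(trimethylsilyl)propynal | C[Si](C)(C)C#CC=O | starting material
12 | lithium [2-(benzyloxy)-4,5-dimethoxyphenyl]acetylide | [Li]C#Cc1cc(OC)c(OC)cc1OCc1ccccc1 | intermediate (not isolated)
13 | 1-[2-(benzyloxy)-4,5-dimethoxyphenyl]-5-(trimethylsilyl)penta-1,4-diyn-3-ol (racemic; present as its lithium alkoxide until methanol is added) | C[Si](C)(C)C#CC(O)C#Cc1cc(OC)c(OC)cc1OCc1ccccc1 | intermediate (not isolated)
14 | 1-[2-(benzyloxy)-4,5-dimethoxyphenyl]penta-1,4-diyn-3-ol (racemic) | C#CC(O)C#Cc1cc(OC)c(OC)cc1OCc1ccccc1 | intermediate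
15 | 1-[2-(benzyloxy)-4,5-dimethoxyphenyl]penta-1,4-diyn-3-one | C#CC(=O)C#Cc1cc(OC)c(OC)cc1OCc1ccccc1 | intermediate
16 | 3-[2-(benzyloxy)-4,5-dimethoxyphenyl]-1-[4,5,6-trimethoxy-6-(trimethylsilyloxy)cyclohexa-1,4-dien-1-yl]prop-2-yn-1-one (racemic) | COC1=C(OC)C(OC)(O[Si](C)(C)C)C(C(=O)C#Cc2cc(OC)c(OC)cc2OCc2ccccc2)=CC1 | intermediate (not isolated)
17 | 3-[2-(benzyloxy)-4,5-dimethoxyphenyl]-1-[3,4-dimethoxy-2-(trimethylsilyloxy)phenyl]prop-2-yn-1-one | C[Si](C)(C)Oc1c(OC)c(OC)ccc1C(=O)C#Cc1cc(OC)c(OC)cc1OCc1ccccc1 | intermediate (not isolated)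
18 | 3-[2-(benzyloxy)-4,5-dimethoxyphenyl]-1-(2-hydroxy-3,4-dimethoxyphenyl)prop-2-yn-1-one | O=C(C#Cc1cc(OC)c(OC)cc1OCc1ccccc1)c1ccc(OC)c(OC)c1O | intermediate
19 | 2-[2-(benzyloxy)-4,5-dimethoxyphenyl]-7,8-dimethoxy-4H-chromen-4-one | COc1ccc2c(c1OC)oc(-c1cc(OC)c(OC)cc1OCc1ccccc1)cc2=O | intermediate
20 | {2-[2-(benzyloxy)-4,5-dimethoxyphenyl]-7,8-dimethoxy-4-oxo-4H-chromen-3-yl}lithium | [Li]c1c(-c2cc(OC)c(OC)cc2OCc2ccccc2)oc2c(OC)c(OC)ccc2c1=O | intermediate (not isolated)
21 | dimethyl {2-[2-(benzyloxy)-4,5-dimethoxyphenyl]-7,8-dimethoxy-4-oxo-4H-chromen-3-yl}boronate | COB(OC)c1c(-c2cc(OC)c(OC)cc2OCc2ccccc2)oc2c(OC)c(OC)ccc2c1=O | intermediate (not isolated)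
22 | 2-[2-(benzyloxy)-4,5-dimethoxyphenyl]-3-hydroxy-7,8-dimethoxy-4H-chromen-4-one | COc1ccc2c(c1OC)oc(-c1cc(OC)c(OC)cc1OCc1ccccc1)c(O)c2=O | intermediate
23 | 2-[2-(benzyloxy)-4,5-dimethoxyphenyl]-3,7,8-trimethoxy-4H-chromen-4-one | COc1ccc2c(c1OC)oc(-c1cc(OC)c(OC)cc1OCc1ccccc1)c(OC)c2=O | intermediate
24 | 2-(2-hydroxy-4,5-dimethoxyphenyl)-3,7,8-trimethoxy-4H-chromen-4-one | COc1cc(O)c(-c2oc3c(OC)c(OC)ccc3c(=O)c2OC)cc1OC | target

**Step count**

Total: 13 steps. Longest linear sequence: 9 steps (steps 5–13 from 8; equally steps 1–4 and 9–13 from 1).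

**Steps most likely to fail**

Step 9. Protodesilylation of the diene by adventitious protons, or oligomerisation of the unhindered terminal ynone, may outrun the cycloaddition; Michael addition without ring closure may also leave open-chain adducts. The fallback sets out from aldehyde 9 and comes back to the route at flavone 19, building the ring A–C3 unit by classical chalcone chemistry instead of cycloaddition. Claisen–Schmidt condensation of 9 with purchased 1-(2-hydroxy-3,4-dimethoxyphenyl)ethan-1-one F1 (KOH, EtOH, rt) should give (2E)-3-[2-(benzyloxy)-4,5-dimethoxyphenyl]-1-(2-hydroxy-3,4-dimethoxyphenyl)prop-2-en-1-one F2. Oxidative cyclisation of this 2'-hydroxychalcone with catalytic I2 in DMSO at 120 °C should then give 19.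

Step 11. β-Elimination of the ring oxygen from the C3-lithiated pyranone (opening of ring C), or addition of the amide base at C2, may compete with boration, and the peroxide may attack the electron-rich rings. The fallback sets out from flavone 19 and comes back at flavonol 22 by electrophilic oxidation instead of metalation. Epoxidation of the C2=C3 bond with dimethyldioxirane (acetone–CH2Cl2, 0 °C) should give the racemic 2,3-epoxide of 19, 2-[2-(benzyloxy)-4,5-dimethoxyphenyl]-2,3-epoxy-7,8-dimethoxychroman-4-one F3. A catalytic amount of p-TsOH in CH2Cl2 should open it at C2, where the cation is stabilised by O1 and ring B, and loss of the C3 proton gives 22.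

Step 10. Because the electron-rich, ortho-substituted ring B lowers the electrophilicity of the β-carbon, 5-exo-dig attack of the phenoxide at the α-carbon (aurone formation) may compete with the 6-endo-dig closure. The fallback sets out from ynone 18 and comes back at flavone 19 by changing the mechanism from direct oxa-Michael addition to amine addition followed by addition–elimination. Conjugate addition of Et2NH (EtOH, rt) should give (2E)-3-[2-(benzyloxy)-4,5-dimethoxyphenyl]-3-(diethylamino)-1-(2-hydroxy-3,4-dimethoxyphenyl)prop-2-en-1-one F4, whose alkene geometry is mobile. On heating in EtOH, the phenol attacks the amine-bearing carbon and expels Et2NH, a path that can only close the six-membered ring.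

**Further compounds**

F1 | step 9 | 1-(2-hydroxy-3,4-dimethoxyphenyl)ethan-1-one (purchased) | CC(=O)c1ccc(OC)c(OC)c1O
F2 | step 9 | (2E)-3-[2-(benzyloxy)-4,5-dimethoxyphenyl]-1-(2-hydroxy-3,4-dimethoxyphenyl)prop-2-en-1-one | O=C(/C=C/c1cc(OC)c(OC)cc1OCc1ccccc1)c1ccc(OC)c(OC)c1O
F3 | step 11 | 2-[2-(benzyloxy)-4,5-dimethoxyphenyl]-2,3-epoxy-7,8-dimethoxychroman-4-one (racemic) | COc1ccc2c(c1OC)OC1(c3cc(OC)c(OC)cc3OCc3ccccc3)OC1C2=O
F4 | step 10 | (2E)-3-[2-(benzyloxy)-4,5-dimethoxyphenyl]-3-(diethylamino)-1-(2-hydroxy-3,4-dimethoxyphenyl)prop-2-en-1-one | CCN(CC)/C(=C/C(=O)c1ccc(OC)c(OC)c1O)c1cc(OC)c(OC)cc1OCc1ccccc1
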